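## Retrosynthetic overview

1. The target is read as epicatechin-(4β→6)-epiafzelechin-(4β→8)-epicatechin-(4β→6)-epicatechin (units U1–U4, top to bottom); the last step is hydrogenolysis of 15 benzyl ethers and 4 C–Br caps.
2. The three interflavan bonds are cut top-down (U1–U2, then U2–U3, then U3–U4). Each is formed from a C4 cation attacked anti to the 3-OH, which gives 3,4-trans directly; reducing a 4-aryl-flavan-3-one would give 3,4-cis, so no interflavan bond is made at the ketone level.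
3. Bromine caps force attack at C6 and stop self-condensation; C4–O and C4–S leaving groups are activated separately by hard and soft promoters.
4. U1, U3 and U4 come intact from (−)-epicatechin. Key disconnection: C4–C4a of U2, closed by attack of the phloroglucinol-type ring on an α-keto carbon made electrophilic as a β-keto sulfoxonium (an enolonium equivalent); both carbons are natively nucleophilic.
5. Ring order: only ring C of U2 is built (aryl ether O1–C2 first, then C4–C4a closure); the resulting flavan-3-one is reduced with dynamic kinetic resolution to set C2 and C3.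

Assumption: in step 9 the (R,R)-TsDPEN ruthenium catalyst is taken as the antipode that gives the (2R,3R) alcohol; if the sense of induction is the reverse, the (S,S) antipode is used with no other change.

## Route

Step 1
Reactants: 1 (−)-epicatechin
Product: 2 5,7,3',4'-tetra-O-benzyl-(−)-epicatechin
Conditions: BnBr (4.4 equiv), K2CO3, DMF, 0 °C → rt
Reagents that add atoms: benzyl bromide, BrCc1ccccc1
Why: Williamson etherification in which K2CO3 deprotonates only the four phenols, so the aliphatic 3-OH stays free and no stereocentre is touched.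

Step 2
Reactants: 2 5,7,3',4'-tetra-O-benzyl-(−)-epicatechin
Product: 3 8-bromo-5,7,3',4'-tetra-O-benzylepicatechin
Conditions: NBS (1.0 equiv), CH2Cl2, −78 °C → rt
Reagents that add atoms: N-bromosuccinimide, O=C1CCC(=O)N1Br
Why: Electrophilic aromatic bromination at C8, the most nucleophilic and least hindered ring A carbon, which leaves C6 as the only nucleophilic site of the future U4.

Step 3
Reactants: 2 5,7,3',4'-tetra-O-benzyl-(−)-epicatechin
Product: 4 4β-(2-ethoxyethoxy)-5,7,3',4'-tetra-O-benzylepicatechin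
Conditions: DDQ (1.5 equiv), 2-ethoxyethanol (5 equiv), CH2Cl2, rt
Reagents that add atoms: 2-ethoxyethanol, CCOCCO
Why: DDQ benzylic oxidation (hydride abstraction at C4) gives a cation stabilized by the ring A oxygens, which the alcohol traps anti to the 3-OH to set the 4β ether.

Step 4
Reactants: 4 4β-(2-ethoxyethoxy)-5,7,3',4'-tetra-O-benzylepicatechin
Product: 5 6,8-dibromo-4β-(2-ethoxyethoxy)-5,7,3',4'-tetra-O-benzylepicatechin
Conditions: NBS (2.1 equiv), CH2Cl2, −20 °C → rt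
Reagents that add atoms: N-bromosuccinimide, O=C1CCC(=O)N1Br
Why: Twofold electrophilic aromatic bromination under neutral conditions caps both C6 and C8 of ring A, so the U1 electrophile has no nucleophilic carbon of its own and cannot self-condense.

Step 5
Reactants: 4 4β-(2-ethoxyethoxy)-5,7,3',4'-tetra-O-benzylepicatechin
Product: 6 4β-(2,6-dimethylphenylsulfanyl)-5,7,3',4'-tetra-O-benzylepicatechin
Conditions: 2,6-Me2C6H3SH (3 equiv), BF3·OEt2 (0.3 equiv), CH2Cl2, −78 → −40 °C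
Reagents that add atoms: 2,6-dimethylbenzenethiol, Cc1cccc(C)c1S
Why: Lewis-acid SN1 exchange in which the excess soft thiol captures the C4 cation anti to the 3-OH (4β) faster than ring A of a second molecule can, installing a latent leaving group that hard Lewis acids do not activate.

Step 6
Reactants: 7 methyl 2-[4-(benzyloxy)phenyl]acetate
Product: 8 methyl 2-[4-(benzyloxy)phenyl]-2-diazoacetate
Conditions: 4-acetamidobenzenesulfonyl azide (1.2 equiv), DBU, MeCN, 0 °C → rt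
Reagents that add atoms: 4-acetamidobenzenesulfonyl azide, CC(=O)Nc1ccc(cc1)S(=O)(=O)N=[N+]=[N-]
Why: Regitz diazo transfer onto the DBU enolate of an arylacetate, a standard route to aryl diazoacetates.

Step 7
Reactants: 8 methyl 2-[4-(benzyloxy)phenyl]-2-diazoacetate; 9 3,5-bis(benzyloxy)phenol
Product: 10 methyl 2-[4-(benzyloxy)phenyl]-2-[3,5-bis(benzyloxy)phenoxy]acetate (racemic)
Conditions: Rh2(OAc)4 (1 mol %), CH2Cl2, rt, slow addition of 8
Reagents that add atoms: none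
Why: Dirhodium-carbenoid O–H insertion through an oxonium ylide and proton shift forms the future O1–C2 aryl ether; the new centre is racemic and is corrected in step 9.

Step 8
Reactants: 10 methyl 2-[4-(benzyloxy)phenyl]-2-[3,5-bis(benzyloxy)phenoxy]acetate (racemic)
Product: 11 1-[4-(benzyloxy)phenyl]-1-[3,5-bis(benzyloxy)phenoxy]-3-(dimethyloxido-λ6-sulfanylidene)propan-2-one (racemic β-keto sulfoxonium ylide)
Conditions: Me3S(O)I (3 equiv), KOtBu (3 equiv), THF, reflux; then 10, 0 °C → rt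
Reagents that add atoms: trimethylsulfoxonium iodide, C[S+](C)(C)=O.[I-]
Why: Acylation of dimethylsulfoxonium methylide by the ester followed by deprotonation gives the stabilized β-keto ylide, a bench-stable stand-in for a diazoketone.

Step 9
Reactants: 11 1-[4-(benzyloxy)phenyl]-1-[3,5-bis(benzyloxy)phenoxy]-3-(dimethyloxido-λ6-sulfanylidene)propan-2-one (racemic β-keto sulfoxonium ylide)
Product: 14 (2R,3R)-5,7-bis(benzyloxy)-2-[4-(benzyloxy)phenyl]chroman-3-ol (5,7,4'-tri-O-benzyl-(−)-epiafzelechin), via sulfoxonium salt 12 (not isolated), via racemic flavan-3-one 13 (not isolated)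
Conditions: (CF3)2CHOH (HFIP), 60 °C; evaporate; then RuCl[(R,R)-TsDPEN](p-cymene) (2 mol %), HCO2H/Et3N (5:2), DMF, 40 °C
Reagents that add atoms: none
Why: Proposed new method: in HFIP the ylide carbon is protonated to salt 12, whose α-keto carbon now carries DMSO as a leaving group and acts as an enolonium (α-carbonyl cation) equivalent, so the ring A carbon ortho to the ether oxygen closes ring C by a 6-exo Friedel–Crafts alkylation that joins two natively nucleophilic carbons (closest known reactions: cyclization of α-carbonyl sulfoxonium ylides onto arenes in fluorinated alcohols and dirhodium-carbenoid closure of aryloxy diazoketones to chroman-3-ones); ketone 13 then racemizes at C2 through its enol under HCO2H/Et3N while the Noyori–Ikariya catalyst reduces one enantiomer faster with hydride delivered anti to the 2-aryl group, so a dynamic kinetic resolution sets C2 (R) and C3 (R) cis in the same pot (closest known reaction: transfer-hydrogenative dynamic kinetic resolution of 2-arylcycloalkanones).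

Step 10
Reactants: 14 5,7,4'-tri-O-benzyl-(−)-epiafzelechin
Product: 15 8-bromo-5,7,4'-tri-O-benzylepiafzelechin
Conditions: NBS (1.0 equiv), CH2Cl2, −78 °C → rt
Reagents that add atoms: N-bromosuccinimide, O=C1CCC(=O)N1Br
Why: Electrophilic aromatic bromination at C8 as in step 2, so that C6 is the only nucleophilic ring carbon of U2.

Step 11
Reactants: 5 6,8-dibromo-4β-(2-ethoxyethoxy)-5,7,3',4'-tetra-O-benzylepicatechin; 15 8-bromo-5,7,4'-tri-O-benzylepiafzelechin
Product: 16 6,8-dibromo-5,7,3',4'-tetra-O-benzylepicatechin-(4β→6)-8-bromo-5,7,4'-tri-O-benzylepiafzelechin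
Conditions: 15 (1.3 equiv), TMSOTf (0.3 equiv), CH2Cl2, −40 → 0 °C
Reagents that add atoms: none
Why: Lewis-acid-catalysed Friedel–Crafts interflavan coupling (SN1) in which C6 of 15, the only free nucleophilic ring carbon in the flask, attacks the C4 cation of 5 anti to its 3-OH, setting 4β (3,4-trans) on U1.

Step 12
Reactants: 16 6,8-dibromo-5,7,3',4'-tetra-O-benzylepicatechin-(4β→6)-8-bromo-5,7,4'-tri-O-benzylepiafzelechin
Product: 17 6,8-dibromo-5,7,3',4'-tetra-O-benzylepicatechin-(4β→6)-8-bromo-4β-(2-ethoxyethoxy)-5,7,4'-tri-O-benzylepiafzelechin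
Conditions: DDQ (2 equiv), 2-ethoxyethanol (10 equiv), CH2Cl2, rt
Reagents that add atoms: 2-ethoxyethanol, CCOCCO
Why: DDQ benzylic oxidation at the only C4 methylene (U2); the diarylmethine C4–H of U1 is shielded by two fully ortho-substituted rings and sits on the electron-poorer dibrominated ring, and the alcohol adds anti to the 3-OH.

Step 13
Reactants: 17 6,8-dibromo-5,7,3',4'-tetra-O-benzylepicatechin-(4β→6)-8-bromo-4β-(2-ethoxyethoxy)-5,7,4'-tri-O-benzylepiafzelechin; 6 4β-(2,6-dimethylphenylsulfanyl)-5,7,3',4'-tetra-O-benzylepicatechin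
Product: 18 6,8-dibromo-5,7,3',4'-tetra-O-benzylepicatechin-(4β→6)-8-bromo-5,7,4'-tri-O-benzylepiafzelechin-(4β→8)-4β-(2,6-dimethylphenylsulfanyl)-5,7,3',4'-tetra-O-benzylepicatechin
Conditions: 6 (2 equiv), BF3·OEt2 (0.3 equiv), CH2Cl2, −78 → −30 °C
Reagents that add atoms: none
Why: The hard Lewis acid ionizes only the C4–O ether of 17 (fully capped, so no self-condensation), and C8 of 6, more nucleophilic than its C6, attacks anti to the 3-OH of U2 to set the 4β→8 bond while the thioether stays intact (orthogonal activation).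

Step 14
Reactants: 18 the U1–U2–U3 thioether trimer; 3 8-bromo-5,7,3',4'-tetra-O-benzylepicatechin
Product: 19 6,8-dibromo-5,7,3',4'-tetra-O-benzylepicatechin-(4β→6)-8-bromo-5,7,4'-tri-O-benzylepiafzelechin-(4β→8)-5,7,3',4'-tetra-O-benzylepicatechin-(4β→6)-8-bromo-5,7,3',4'-tetra-O-benzylepicatechin
Conditions: 3 (3 equiv), AgBF4 (2 equiv), NaHCO3, 4 Å MS, THF/CH2Cl2, −20 °C → rt
Reagents that add atoms: none
Why: Thiophilic monovalent silver ionizes the C4–S bond of U3, and C6 of 3 (C8 capped) attacks the cation anti to the 3-OH, giving the 4β→6 bond by a silver-promoted Friedel–Crafts coupling; the bicarbonate takes up the acid so the earlier interflavan bonds are not cleaved.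

Step 15
Reactants: 19 the fully protected tetramer
Product: 20 epicatechin-(4β→6)-epiafzelechin-(4β→8)-epicatechin-(4β→6)-epicatechin (CNP0103636.1)
Conditions: H2 (5 bar), Pd(OH)2/C, NaHCO3 (4 equiv), THF/MeOH/H2O, rt
Reagents that add atoms: none
Why: Hydrogenolysis removes all 15 benzyl ethers and hydrodebrominates the 4 aryl bromides in one operation, with bicarbonate buffering the HBr so that the acid-labile interflavan bonds and all 12 stereocentres are untouched.

## Compound list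

1 | (−)-epicatechin | O[C@@H]1Cc2c(O)cc(O)cc2O[C@@H]1c1ccc(O)c(O)c1 | starting material
2 | 5,7,3',4'-tetra-O-benzyl-(−)-epicatechin | O[C@@H]1Cc2c(OCc3ccccc3)cc(OCc3ccccc3)cc2O[C@@H]1c1ccc(OCc2ccccc2)c(OCc2ccccc2)c1 | intermediate
3 | 8-bromo-5,7,3',4'-tetra-O-benzylepicatechin | O[C@@H]1Cc2c(OCc3ccccc3)cc(OCc3ccccc3)c(Br)c2O[C@@H]1c1ccc(OCc2ccccc2)c(OCc2ccccc2)c1 | intermediate
4 | 4β-(2-ethoxyethoxy)-5,7,3',4'-tetra-O-benzylepicatechin | O[C@@H]1[C@@H](OCCOCC)c2c(OCc3ccccc3)cc(OCc3ccccc3)cc2O[C@@H]1c1ccc(OCc2ccccc2)c(OCc2ccccc2)c1 | intermediate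
5 | 6,8-dibromo-4β-(2-ethoxyethoxy)-5,7,3',4'-tetra-O-benzylepicatechin | O[C@@H]1[C@@H](OCCOCC)c2c(OCc3ccccc3)c(Br)c(OCc3ccccc3)c(Br)c2O[C@@H]1c1ccc(OCc2ccccc2)c(OCc2ccccc2)c1 | intermediate
6 | 4β-(2,6-dimethylphenylsulfanyl)-5,7,3',4'-tetra-O-benzylepicatechin | O[C@@H]1[C@@H](Sc3c(C)cccc3C)c2c(OCc3ccccc3)cc(OCc3ccccc3)cc2O[C@@H]1c1ccc(OCc2ccccc2)c(OCc2ccccc2)c1 | intermediate
7 | methyl 2-[4-(benzyloxy)phenyl]acetate | COC(=O)Cc1ccc(OCc2ccccc2)cc1 | starting material
8 | methyl 2-[4-(benzyloxy)phenyl]-2-diazoacetate | COC(=O)C(=[N+]=[N-])c1ccc(OCc2ccccc2)cc1 | intermediate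
9 | 3,5-bis(benzyloxy)phenol | Oc1cc(OCc2ccccc2)cc(OCc2ccccc2)c1 | starting material
10 | methyl 2-[4-(benzyloxy)phenyl]-2-[3,5-bis(benzyloxy)phenoxy]acetate (racemic) | COC(=O)C(Oc1cc(OCc2ccccc2)cc(OCc2ccccc2)c1)c1ccc(OCc2ccccc2)cc1 | intermediate
11 | 1-[4-(benzyloxy)phenyl]-1-[3,5-bis(benzyloxy)phenoxy]-3-(dimethyloxido-λ6-sulfanylidene)propan-2-one (racemic β-keto sulfoxonium ylide) | C[S+](C)(=O)[CH-]C(=O)C(Oc1cc(OCc2ccccc2)cc(OCc2ccccc2)c1)c1ccc(OCc2ccccc2)cc1 | intermediate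
12 | {3-[4-(benzyloxy)phenyl]-3-[3,5-bis(benzyloxy)phenoxy]-2-oxopropyl}dimethylsulfoxonium hexafluoroisopropoxide (racemic) | C[S+](C)(=O)CC(=O)C(Oc1cc(OCc2ccccc2)cc(OCc2ccccc2)c1)c1ccc(OCc2ccccc2)cc1.[O-]C(C(F)(F)F)C(F)(F)F | intermediate (not isolated)
13 | rac-5,7-bis(benzyloxy)-2-[4-(benzyloxy)phenyl]chroman-3-one | O=C1Cc2c(OCc3ccccc3)cc(OCc3ccccc3)cc2OC1c1ccc(OCc2ccccc2)cc1 | intermediate (not isolated)
14 | (2R,3R)-5,7-bis(benzyloxy)-2-[4-(benzyloxy)phenyl]chroman-3-ol (5,7,4'-tri-O-benzyl-(−)-epiafzelechin) | O[C@@H]1Cc2c(OCc3ccccc3)cc(OCc3ccccc3)cc2O[C@@H]1c1ccc(OCc2ccccc2)cc1 | intermediate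
15 | 8-bromo-5,7,4'-tri-O-benzylepiafzelechin | O[C@@H]1Cc2c(OCc3ccccc3)cc(OCc3ccccc3)c(Br)c2O[C@@H]1c1ccc(OCc2ccccc2)cc1 | intermediate
16 | 6,8-dibromo-5,7,3',4'-tetra-O-benzylepicatechin-(4β→6)-8-bromo-5,7,4'-tri-O-benzylepiafzelechin | O[C@@H]1Cc2c(OCc3ccccc3)c([C@H]3c4c(OCc5ccccc5)c(Br)c(OCc5ccccc5)c(Br)c4O[C@H](c4ccc(OCc5ccccc5)c(OCc5ccccc5)c4)[C@@H]3O)c(OCc3ccccc3)c(Br)c2O[C@@H]1c1ccc(OCc2ccccc2)cc1 | intermediate
17 | 6,8-dibromo-5,7,3',4'-tetra-O-benzylepicatechin-(4β→6)-8-bromo-4β-(2-ethoxyethoxy)-5,7,4'-tri-O-benzylepiafzelechin | O[C@@H]1[C@@H](OCCOCC)c2c(OCc3ccccc3)c([C@H]3c4c(OCc5ccccc5)c(Br)c(OCc5ccccc5)c(Br)c4O[C@H](c4ccc(OCc5ccccc5)c(OCc5ccccc5)c4)[C@@H]3O)c(OCc3ccccc3)c(Br)c2O[C@@H]1c1ccc(OCc2ccccc2)cc1 | intermediate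
18 | 6,8-dibromo-5,7,3',4'-tetra-O-benzylepicatechin-(4β→6)-8-bromo-5,7,4'-tri-O-benzylepiafzelechin-(4β→8)-4β-(2,6-dimethylphenylsulfanyl)-5,7,3',4'-tetra-O-benzylepicatechin | O[C@@H]1[C@@H](c3c(OCc4ccccc4)cc(OCc4ccccc4)c4c3O[C@H](c3ccc(OCc5ccccc5)c(OCc5ccccc5)c3)[C@H](O)[C@H]4Sc3c(C)cccc3C)c2c(OCc3ccccc3)c([C@H]3c4c(OCc5ccccc5)c(Br)c(OCc5ccccc5)c(Br)c4O[C@H](c4ccc(OCc5ccccc5)c(OCc5ccccc5)c4)[C@@H]3O)c(OCc3ccccc3)c(Br)c2O[C@@H]1c1ccc(OCc2ccccc2)cc1 | intermediate
19 | 6,8-dibromo-5,7,3',4'-tetra-O-benzylepicatechin-(4β→6)-8-bromo-5,7,4'-tri-O-benzylepiafzelechin-(4β→8)-5,7,3',4'-tetra-O-benzylepicatechin-(4β→6)-8-bromo-5,7,3',4'-tetra-O-benzylepicatechin | O[C@@H]1[C@@H](c3c(OCc4ccccc4)cc(OCc4ccccc4)c4c3O[C@H](c3ccc(OCc5ccccc5)c(OCc5ccccc5)c3)[C@H](O)[C@H]4c3c(OCc4ccccc4)c(Br)c4c(c3OCc3ccccc3)C[C@@H](O)[C@@H](c3ccc(OCc5ccccc5)c(OCc5ccccc5)c3)O4)c2c(OCc3ccccc3)c([C@H]3c4c(OCc5ccccc5)c(Br)c(OCc5ccccc5)c(Br)c4O[C@H](c4ccc(OCc5ccccc5)c(OCc5ccccc5)c4)[C@@H]3O)c(OCc3ccccc3)c(Br)c2O[C@@H]1c1ccc(OCc2ccccc2)cc1 | intermediate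
20 | epicatechin-(4β→6)-epiafzelechin-(4β→8)-epicatechin-(4β→6)-epicatechin (CNP0103636.1) | Oc1ccc([C@H]2Oc3cc(O)c([C@H]4c5c(O)cc(O)cc5O[C@H](c5ccc(O)c(O)c5)[C@@H]4O)c(O)c3[C@H](c3c(O)cc(O)c4c3O[C@H](c3ccc(O)c(O)c3)[C@H](O)[C@H]4c3c(O)cc4c(c3O)C[C@@H](O)[C@@H](c3ccc(O)c(O)c3)O4)[C@H]2O)cc1 | target

## Step count and risks

Total: 15 steps. Longest linear sequence: 10 steps (7 → 8 → 10 → 11 → 14 → 15 → 16 → 17 → 18 → 19 → 20, steps 6–15).

**Step 12 (DDQ oxidation of dimer 16).** The ring A ethers of U2 are now flanked on both sides and donate less, so hydride abstraction may be slow or may compete with attack at the diarylmethine of U1. The fallback sets out from 15 and 5 and comes back at 17, bypassing oxidation of any dimer. Monomer 15 is oxidized with DDQ and 2-ethoxyethanol to 8-bromo-4β-(2-ethoxyethoxy)-5,7,4'-tri-O-benzylepiafzelechin F6. In parallel 5 is exchanged with 2,6-dimethylbenzenethiol and BF3·OEt2 to 6,8-dibromo-4β-(2,6-dimethylphenylsulfanyl)-5,7,3',4'-tetra-O-benzylepicatechin F7. AgBF4 then ionizes only the C4–S bond of F7, and C6 of F6, whose C4–O ether is inert to the soft promoter, attacks to give 17.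

**Step 9 (ring closure and reduction in one pot).** The sulfoxonium closure may be slow or give intermolecular alkylation, and the ketone is too labile to purify between the two stages. The fallback sets out from 10 and comes back at 13, now isolated, using a metal carbenoid for the same bond. Ester 10 is saponified with LiOH to 2-[4-(benzyloxy)phenyl]-2-[3,5-bis(benzyloxy)phenoxy]acetic acid F1. The acid is activated with ethyl chloroformate and Et3N as the mixed anhydride ethoxycarbonyl 2-[4-(benzyloxy)phenyl]-2-[3,5-bis(benzyloxy)phenoxy]acetate F2. Diazomethane converts this to the diazoketone 1-[4-(benzyloxy)phenyl]-1-[3,5-bis(benzyloxy)phenoxy]-3-diazopropan-2-one F3. Rh2(OAc)4 in CH2Cl2 then closes ring C by carbenoid aromatic substitution to 13, which is reduced under the second-stage conditions of step 9.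

**Step 11 (coupling of the doubly brominated electrophile 5 with hindered C6 of 15).** Two bromines twist and deactivate the ring A ethers, so the cation may form too slowly. The fallback sets out from 3 and 15 and comes back at 16. Compound 3 is oxidized with DDQ and 2-ethoxyethanol to the singly capped, more easily ionized 8-bromo-4β-(2-ethoxyethoxy)-5,7,3',4'-tetra-O-benzylepicatechin F4. F4 is added slowly to 3 equiv of 15 and catalytic TMSOTf (excess 15 recovered) to give 8-bromo-5,7,3',4'-tetra-O-benzylepicatechin-(4β→6)-8-bromo-5,7,4'-tri-O-benzylepiafzelechin F5. One equivalent of NBS then brominates the only free ring A carbon (C6 of the upper unit) to give 16.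

Further compounds

F1 | step 9 | 2-[4-(benzyloxy)phenyl]-2-[3,5-bis(benzyloxy)phenoxy]acetic acid (racemic) | OC(=O)C(Oc1cc(OCc2ccccc2)cc(OCc2ccccc2)c1)c1ccc(OCc2ccccc2)cc1
F2 | step 9 | ethoxycarbonyl 2-[4-(benzyloxy)phenyl]-2-[3,5-bis(benzyloxy)phenoxy]acetate (racemic mixed anhydride) | CCOC(=O)OC(=O)C(Oc1cc(OCc2ccccc2)cc(OCc2ccccc2)c1)c1ccc(OCc2ccccc2)cc1
F3 | step 9 | 1-[4-(benzyloxy)phenyl]-1-[3,5-bis(benzyloxy)phenoxy]-3-diazopropan-2-one (racemic) | [N-]=[N+]=CC(=O)C(Oc1cc(OCc2ccccc2)cc(OCc2ccccc2)c1)c1ccc(OCc2ccccc2)cc1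
F4 | step 11 | 8-bromo-4β-(2-ethoxyethoxy)-5,7,3',4'-tetra-O-benzylepicatechin | O[C@@H]1[C@@H](OCCOCC)c2c(OCc3ccccc3)cc(OCc3ccccc3)c(Br)c2O[C@@H]1c1ccc(OCc2ccccc2)c(OCc2ccccc2)c1
F5 | step 11 | 8-bromo-5,7,3',4'-tetra-O-benzylepicatechin-(4β→6)-8-bromo-5,7,4'-tri-O-benzylepiafzelechin | O[C@@H]1Cc2c(OCc3ccccc3)c([C@H]3c4c(OCc5ccccc5)cc(OCc5ccccc5)c(Br)c4O[C@H](c4ccc(OCc5ccccc5)c(OCc5ccccc5)c4)[C@@H]3O)c(OCc3ccccc3)c(Br)c2O[C@@H]1c1ccc(OCc2ccccc2)cc1
F6 | step 12 | 8-bromo-4β-(2-ethoxyethoxy)-5,7,4'-tri-O-benzylepiafzelechin | O[C@@H]1[C@@H](OCCOCC)c2c(OCc3ccccc3)cc(OCc3ccccc3)c(Br)c2O[C@@H]1c1ccc(OCc2ccccc2)cc1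
F7 | step 12 | 6,8-dibromo-4β-(2,6-dimethylphenylsulfanyl)-5,7,3',4'-tetra-O-benzylepicatechin | O[C@@H]1[C@@H](Sc3c(C)cccc3C)c2c(OCc3ccccc3)c(Br)c(OCc3ccccc3)c(Br)c2O[C@@H]1c1ccc(OCc2ccccc2)c(OCc2ccccc2)c1
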